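**Retrosynthetic overview**

1. The feature the route rests on is ring A: C5, C6, C7 and C8 all bear oxygen in the order OH, OMe, OH, OMe, with the C5 and C8 oxygens para. A four-carbon squarate unit supplies C5–C8 with all four oxygens in place.
2. Ring A is the only ring made and is made last. The C8–C8a bond closes when the 4-hydroxycyclobutenone on pyranone C5 (12) opens thermally to a dienylketene that cyclises onto pyranone C6, giving 15.
3. Carbinol 12 comes from the pyranon-5-ylmagnesium reagent (from iodide 8) and methyl tert-butyl squarate 10, made from dimethyl squarate.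
4. Ring C is bought as 3-hydroxy-4H-pyran-4-one and ring B as 2-methoxyresorcinol. They are joined by Suzuki–Miyaura coupling (3 + 6), followed by iodination at pyranone C5.
5. After ring closure: methylation of the non-chelated 8-OH, acid cleavage of the tert-butyl ether, and methanolysis of the ring B pivalates.

Key step: step 9

Assumption 1: the organomagnesium is taken to attack squarate 10 at the carbonyl whose neighbouring carbon carries OMe, because the tert-butoxy group shields the other carbonyl. This places OMe at C6 and O-tert-butyl at C7.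

Assumption 2: the ring B phenols are carried as pivalates instead of ethers. This keeps ring B inert to electrophilic iodine in step 6 and leaves only one unhindered aryl C–H for borylation in step 2.

**Route**

Step 1
Reactants: 1 2-methoxybenzene-1,3-diol
Product: 2 2-methoxy-1,3-phenylene bis(2,2-dimethylpropanoate)
Conditions: PivCl, Et3N, DMAP (cat.), CH2Cl2, 0 °C to rt
Reagents that add atoms: pivaloyl chloride, CC(C)(C)C(=O)Cl
Why: Base-mediated O-acylation of both phenols should be clean and gives esters that withdraw electron density from ring B.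

Step 2
Reactants: 2 2-methoxy-1,3-phenylene bis(2,2-dimethylpropanoate)
Product: 3 2-methoxy-5-(4,4,5,5-tetramethyl-1,3,2-dioxaborolan-2-yl)-1,3-phenylene bis(2,2-dimethylpropanoate)
Conditions: B2pin2, [Ir(OMe)(cod)]2 (1.5 mol%), 4,4'-di-tert-butyl-2,2'-bipyridine (3 mol%), THF, 80 °C
Reagents that add atoms: bis(pinacolato)diboron, CC1(C)OB(OC1(C)C)B1OC(C)(C)C(C)(C)O1
Why: Iridium-catalysed aromatic C–H borylation is governed by sterics, and C5 is the only C–H with no ortho substituent.

Step 3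
Reactants: 4 3-hydroxy-4H-pyran-4-one
Product: 5 2-bromo-3-hydroxy-4H-pyran-4-one
Conditions: NBS (1.0 equiv), MeCN, 0 °C to rt
Reagents that add atoms: N-bromosuccinimide, O=C1CCC(=O)N1Br
Why: Electrophilic bromination of a 3-hydroxy-4-pyranone goes to C2, the enol carbon ortho to the hydroxyl.

Step 4
Reactants: 5 2-bromo-3-hydroxy-4H-pyran-4-one
Product: 6 2-bromo-3-methoxy-4H-pyran-4-one
Conditions: MeI, K2CO3, acetone, rt
Reagents that add atoms: iodomethane, CI
Why: Williamson O-methylation of the acidic enolic hydroxyl installs the C3 methoxyl of the target.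

Step 5
Reactants: 3 2-methoxy-5-(4,4,5,5-tetramethyl-1,3,2-dioxaborolan-2-yl)-1,3-phenylene bis(2,2-dimethylpropanoate); 6 2-bromo-3-methoxy-4H-pyran-4-one
Product: 7 2-methoxy-5-(3-methoxy-4-oxo-4H-pyran-2-yl)-1,3-phenylene bis(2,2-dimethylpropanoate)
Conditions: PdCl2(dppf) (3 mol%), K3PO4, 1,4-dioxane/H2O 9:1, 70 °C
Reagents that add atoms: none
Why: Suzuki–Miyaura coupling should proceed readily at the C2 bromide, a vinylogous acyl bromide, and aryl pivalates tolerate the mild phosphate base.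

Step 6
Reactants: 7 2-methoxy-5-(3-methoxy-4-oxo-4H-pyran-2-yl)-1,3-phenylene bis(2,2-dimethylpropanoate)
Product: 8 5-(5-iodo-3-methoxy-4-oxo-4H-pyran-2-yl)-2-methoxy-1,3-phenylene bis(2,2-dimethylpropanoate)
Conditions: I2 (0.6 equiv), (NH4)2Ce(NO3)6 (1.1 equiv), MeCN, 65 °C
Reagents that add atoms: iodine, II
Why: Oxidant-assisted electrophilic iodination attacks C5, the carbon beta to the ring oxygen and alpha to the carbonyl (the position iodinated in chromones and flavones), while ring B is deactivated by its two acyloxy groups.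

Step 7
Reactants: 9 dimethyl squarate (3,4-dimethoxycyclobut-3-ene-1,2-dione)
Product: 10 3-tert-butoxy-4-methoxycyclobut-3-ene-1,2-dione
Conditions: LiOtBu (1.0 equiv), THF, −78 to −40 °C; sat. aq NH4Cl
Reagents that add atoms: lithium tert-butoxide, [Li+].CC(C)(C)[O-]
Why: Alkoxide exchange by addition–elimination at the vinylogous ester carbon should stop after one exchange, since the second site is hindered by the new tert-butoxy group and lithium methoxide is the weaker base.

Step 8
Reactants: 8 5-(5-iodo-3-methoxy-4-oxo-4H-pyran-2-yl)-2-methoxy-1,3-phenylene bis(2,2-dimethylpropanoate); 10 3-tert-butoxy-4-methoxycyclobut-3-ene-1,2-dione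
Product: 12 racemic 5-[5-(3-tert-butoxy-1-hydroxy-2-methoxy-4-oxocyclobut-2-en-1-yl)-3-methoxy-4-oxo-4H-pyran-2-yl]-2-methoxy-1,3-phenylene bis(2,2-dimethylpropanoate), via pyranon-5-ylmagnesium chloride 11 (not isolated)
Conditions: iPrMgCl·LiCl (1.1 equiv), THF, −40 °C; then 10, −78 to −30 °C; sat. aq NH4Cl
Reagents that add atoms: none
Why: Iodine–magnesium exchange at the alpha-iodo enone carbon is fast at low temperature and tolerates pivalates, and 1,2-addition to the squarate carbonyl next to the methoxy-bearing carbon should give the carbinol, whose stereocentre forms racemic and is destroyed in step 9.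

Step 9
Reactants: 12 racemic 5-[5-(3-tert-butoxy-1-hydroxy-2-methoxy-4-oxocyclobut-2-en-1-yl)-3-methoxy-4-oxo-4H-pyran-2-yl]-2-methoxy-1,3-phenylene bis(2,2-dimethylpropanoate)
Product: 15 5-(7-tert-butoxy-5,8-dihydroxy-3,6-dimethoxy-4-oxo-4H-chromen-2-yl)-2-methoxy-1,3-phenylene bis(2,2-dimethylpropanoate), via (Z)-dienylketene 13 (not isolated), via 8aH-chromene-4,8-dione tautomer 14 (not isolated)
Conditions: toluene (degassed, 0.02 M), 110 °C, Ar
Reagents that add atoms: none
Why: Heating should cleave the C(=O)–C(OH) bond of the cyclobutenone by conrotatory 4π electrocyclic opening, with the hydroxyl rotating outward, to give the (Z)-dienylketene 13 with the pyranone cis to the ketene. A thermally allowed disrotatory 6π electrocyclisation over the ketene C=C, the enol C=C and the pyranone C5=C6 bond then joins the ketene carbon to pyranone C6 (the C8–C8a bond) and closes six-membered ring A as dienone 14, which tautomerises to the aromatic 5,8-hydroquinone 15. The closest known reaction type is the Moore rearrangement of 4-aryl- and 4-heteroaryl-4-hydroxycyclobutenones to fused hydroquinones. No stereocentre remains, since the carbinol carbon becomes sp2 C5 and the transient C8a centre of 14 is lost on aromatisation. The step needs ring closure at carbon instead of capture of the ketene by the hydroxyl, and a single closure site; outward rotation of the donor hydroxyl turns the pyranone toward the ketene, and C6 is the only free ortho carbon because the other neighbour of C5 is the C4 carbonyl. The order OMe at C6 and O-tert-butyl at C7 is carried over unchanged from 12.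

Step 10
Reactants: 15 5-(7-tert-butoxy-5,8-dihydroxy-3,6-dimethoxy-4-oxo-4H-chromen-2-yl)-2-methoxy-1,3-phenylene bis(2,2-dimethylpropanoate)
Product: 16 5-(7-tert-butoxy-5-hydroxy-3,6,8-trimethoxy-4-oxo-4H-chromen-2-yl)-2-methoxy-1,3-phenylene bis(2,2-dimethylpropanoate)
Conditions: MeI (1.1 equiv), K2CO3, acetone (degassed), rt, Ar
Reagents that add atoms: iodomethane, CI
Why: The 5-hydroxyl is held in a hydrogen-bond chelate with the C4 carbonyl, so Williamson methylation with a mild base should take place only at the free 8-hydroxyl.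

Step 11
Reactants: 16 5-(7-tert-butoxy-5-hydroxy-3,6,8-trimethoxy-4-oxo-4H-chromen-2-yl)-2-methoxy-1,3-phenylene bis(2,2-dimethylpropanoate)
Product: 17 5-(5,7-dihydroxy-3,6,8-trimethoxy-4-oxo-4H-chromen-2-yl)-2-methoxy-1,3-phenylene bis(2,2-dimethylpropanoate)
Conditions: TFA/CH2Cl2 1:4, 0 °C to rt
Reagents that add atoms: none
Why: Acidolysis of the aryl tert-butyl ether frees the 7-hydroxyl while methyl ethers and pivalates are stable, and neither ring offers a site for tert-butylation (ring A is fully substituted, ring B is deactivated).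

Step 12
Reactants: 17 5-(5,7-dihydroxy-3,6,8-trimethoxy-4-oxo-4H-chromen-2-yl)-2-methoxy-1,3-phenylene bis(2,2-dimethylpropanoate)
Product: 18 5,7,3',5'-tetrahydroxy-3,6,8,4'-tetramethoxyflavone
Conditions: K2CO3, MeOH (degassed), rt to 40 °C, Ar; then 1 M HCl
Reagents that add atoms: none
Why: Base-mediated transesterification of the two aryl pivalates with methanol should release the 3'- and 5'-hydroxyls without touching the methyl ethers or the flavone core.

**Compound list**

1 | 2-methoxybenzene-1,3-diol | COc1c(O)cccc1O | starting material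
2 | 2-methoxy-1,3-phenylene bis(2,2-dimethylpropanoate) | COc1c(OC(=O)C(C)(C)C)cccc1OC(=O)C(C)(C)C | intermediate
3 | 2-methoxy-5-(4,4,5,5-tetramethyl-1,3,2-dioxaborolan-2-yl)-1,3-phenylene bis(2,2-dimethylpropanoate) | COc1c(OC(=O)C(C)(C)C)cc(B2OC(C)(C)C(C)(C)O2)cc1OC(=O)C(C)(C)C | intermediate
4 | 3-hydroxy-4H-pyran-4-one | O=c1ccocc1O | starting material
5 | 2-bromo-3-hydroxy-4H-pyran-4-one | O=c1ccoc(Br)c1O | intermediate
6 | 2-bromo-3-methoxy-4H-pyran-4-one | COc1c(Br)occc1=O | intermediate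
7 | 2-methoxy-5-(3-methoxy-4-oxo-4H-pyran-2-yl)-1,3-phenylene bis(2,2-dimethylpropanoate) | COc1c(-c2cc(OC(=O)C(C)(C)C)c(OC)c(OC(=O)C(C)(C)C)c2)occc1=O | intermediate
8 | 5-(5-iodo-3-methoxy-4-oxo-4H-pyran-2-yl)-2-methoxy-1,3-phenylene bis(2,2-dimethylpropanoate) | COc1c(-c2cc(OC(=O)C(C)(C)C)c(OC)c(OC(=O)C(C)(C)C)c2)occ(I)c1=O | intermediate
9 | dimethyl squarate (3,4-dimethoxycyclobut-3-ene-1,2-dione) | COC1=C(OC)C(=O)C1=O | starting material
10 | 3-tert-butoxy-4-methoxycyclobut-3-ene-1,2-dione | COC1=C(OC(C)(C)C)C(=O)C1=O | intermediate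
11 | pyranon-5-ylmagnesium chloride (magnesium in place of iodine in 8) | COc1c(-c2cc(OC(=O)C(C)(C)C)c(OC)c(OC(=O)C(C)(C)C)c2)occ([Mg]Cl)c1=O | intermediate
12 | racemic 5-[5-(3-tert-butoxy-1-hydroxy-2-methoxy-4-oxocyclobut-2-en-1-yl)-3-methoxy-4-oxo-4H-pyran-2-yl]-2-methoxy-1,3-phenylene bis(2,2-dimethylpropanoate) | COC1=C(OC(C)(C)C)C(=O)C1(O)c1coc(-c2cc(OC(=O)C(C)(C)C)c(OC)c(OC(=O)C(C)(C)C)c2)c(OC)c1=O | intermediate
13 | (Z)-dienylketene: 5-[5-[(1Z)-3-tert-butoxy-1-hydroxy-2-methoxy-4-oxobuta-1,3-dien-1-yl]-3-methoxy-4-oxo-4H-pyran-2-yl]-2-methoxy-1,3-phenylene bis(2,2-dimethylpropanoate) | O=C=C(OC(C)(C)C)/C(OC)=C(/O)c1coc(-c2cc(OC(=O)C(C)(C)C)c(OC)c(OC(=O)C(C)(C)C)c2)c(OC)c1=O | intermediate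
14 | 8aH-chromene-4,8-dione tautomer of 15 (racemic at C8a) | COC1=C(c2cc(OC(=O)C(C)(C)C)c(OC)c(OC(=O)C(C)(C)C)c2)OC2C(=O)C(OC(C)(C)C)=C(OC)C(O)=C2C1=O | intermediate
15 | 5-(7-tert-butoxy-5,8-dihydroxy-3,6-dimethoxy-4-oxo-4H-chromen-2-yl)-2-methoxy-1,3-phenylene bis(2,2-dimethylpropanoate) | COc1c(OC(=O)C(C)(C)C)cc(-c2oc3c(O)c(OC(C)(C)C)c(OC)c(O)c3c(=O)c2OC)cc1OC(=O)C(C)(C)C | intermediate
16 | 5-(7-tert-butoxy-5-hydroxy-3,6,8-trimethoxy-4-oxo-4H-chromen-2-yl)-2-methoxy-1,3-phenylene bis(2,2-dimethylpropanoate) | COc1c(OC(=O)C(C)(C)C)cc(-c2oc3c(OC)c(OC(C)(C)C)c(OC)c(O)c3c(=O)c2OC)cc1OC(=O)C(C)(C)C | intermediate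
17 | 5-(5,7-dihydroxy-3,6,8-trimethoxy-4-oxo-4H-chromen-2-yl)-2-methoxy-1,3-phenylene bis(2,2-dimethylpropanoate) | COc1c(OC(=O)C(C)(C)C)cc(-c2oc3c(OC)c(O)c(OC)c(O)c3c(=O)c2OC)cc1OC(=O)C(C)(C)C | intermediate
18 | 5,7,3',5'-tetrahydroxy-3,6,8,4'-tetramethoxyflavone | COc1c(O)cc(-c2oc3c(OC)c(O)c(OC)c(O)c3c(=O)c2OC)cc1O | target

**Step count**

Total steps: 12. Longest linear sequence: 9 (steps 1, 2, 5, 6, 8, 9, 10, 11, 12).

**Steps most likely to fail**

Step 9. The ketene may be captured by the neighbouring hydroxyl (lactonisation) instead of closing on carbon, or the tert-butyl group may be lost thermally before closure. The fallback sets out from 12 and returns at 15. The carbinol is silylated (TMSCl, imidazole, DMF) to the trimethylsilyl ether F1. Thermolysis in toluene at 110 °C then passes through the silyloxy dienylketene F2 and the silyloxy 8aH-dienone F3 to the 5-trimethylsilyloxy flavone F4. Methanolysis (MeOH, PPTS cat.) gives 15. With the oxygen capped, the lactonisation pathway is closed.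

Step 8. The organomagnesium may attack the carbonyl next to the tert-butoxy-bearing carbon, because the steric bias is opposed by a small electronic bias, and this would exchange the C6 and C7 substituents. The fallback sets out from 8 and returns at 17; it does not depend on which carbonyl is attacked.
- Reagent 11, formed as in step 8, is added to purchased di-tert-butyl squarate to give the di-tert-butoxy carbinol F5.
- Thermolysis passes through the dienylketene F6 and the 8aH-dienone F7 to the 6,7-di-tert-butoxy-5,8-dihydroxy flavone F8.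
- Methylation of the free 8-hydroxyl (MeI, K2CO3) gives the 8-methyl ether F9, and TFA removes both tert-butyl groups to give the 5,6,7-trihydroxy flavone F10.
- Benzylation of the most acidic 7-hydroxyl with one equivalent of BnBr and K2CO3 gives the 7-benzyl ether F11.
- Methylation of the 6-hydroxyl, with the 5-hydroxyl chelated, gives the 6-methyl ether F12, and hydrogenolysis (H2, Pd/C) gives 17.

Step 7. Exchange may run on to the di-tert-butyl ester, or the alkoxide may cleave the four-membered ring. The fallback sets out from 9 and returns at 10. Monosaponification with one equivalent of NaOH and acidification gives methyl hydrogen squarate F13. Ag2O in water gives the silver salt F14, and alkylation with tert-butyl chloride in ether gives 10.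

**Further compounds**

F1 | step 9 | trimethylsilyl ether of 12 (racemic) | COC1=C(OC(C)(C)C)C(=O)C1(O[Si](C)(C)C)c1coc(-c2cc(OC(=O)C(C)(C)C)c(OC)c(OC(=O)C(C)(C)C)c2)c(OC)c1=O
F2 | step 9 | (Z)-silyloxy dienylketene from F1 | O=C=C(OC(C)(C)C)/C(OC)=C(/O[Si](C)(C)C)c1coc(-c2cc(OC(=O)C(C)(C)C)c(OC)c(OC(=O)C(C)(C)C)c2)c(OC)c1=O
F3 | step 9 | silyloxy 8aH-chromene-4,8-dione from F2 (racemic at C8a) | COC1=C(c2cc(OC(=O)C(C)(C)C)c(OC)c(OC(=O)C(C)(C)C)c2)OC2C(=O)C(OC(C)(C)C)=C(OC)C(O[Si](C)(C)C)=C2C1=O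
F4 | step 9 | 5-[7-tert-butoxy-8-hydroxy-3,6-dimethoxy-4-oxo-5-(trimethylsilyloxy)-4H-chromen-2-yl]-2-methoxy-1,3-phenylene bis(2,2-dimethylpropanoate) | COc1c(OC(=O)C(C)(C)C)cc(-c2oc3c(O)c(OC(C)(C)C)c(OC)c(O[Si](C)(C)C)c3c(=O)c2OC)cc1OC(=O)C(C)(C)C
F5 | step 8 | racemic 5-[5-(2,3-di-tert-butoxy-1-hydroxy-4-oxocyclobut-2-en-1-yl)-3-methoxy-4-oxo-4H-pyran-2-yl]-2-methoxy-1,3-phenylene bis(2,2-dimethylpropanoate) | CC(C)(C)OC1=C(OC(C)(C)C)C(=O)C1(O)c1coc(-c2cc(OC(=O)C(C)(C)C)c(OC)c(OC(=O)C(C)(C)C)c2)c(OC)c1=O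
F6 | step 8 | (Z)-di-tert-butoxy dienylketene from F5 | O=C=C(OC(C)(C)C)/C(OC(C)(C)C)=C(/O)c1coc(-c2cc(OC(=O)C(C)(C)C)c(OC)c(OC(=O)C(C)(C)C)c2)c(OC)c1=O
F7 | step 8 | di-tert-butoxy 8aH-chromene-4,8-dione from F6 (racemic at C8a) | COC1=C(c2cc(OC(=O)C(C)(C)C)c(OC)c(OC(=O)C(C)(C)C)c2)OC2C(=O)C(OC(C)(C)C)=C(OC(C)(C)C)C(O)=C2C1=O
F8 | step 8 | 5-(6,7-di-tert-butoxy-5,8-dihydroxy-3-methoxy-4-oxo-4H-chromen-2-yl)-2-methoxy-1,3-phenylene bis(2,2-dimethylpropanoate) | COc1c(OC(=O)C(C)(C)C)cc(-c2oc3c(O)c(OC(C)(C)C)c(OC(C)(C)C)c(O)c3c(=O)c2OC)cc1OC(=O)C(C)(C)C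
F9 | step 8 | 5-(6,7-di-tert-butoxy-5-hydroxy-3,8-dimethoxy-4-oxo-4H-chromen-2-yl)-2-methoxy-1,3-phenylene bis(2,2-dimethylpropanoate) | COc1c(OC(=O)C(C)(C)C)cc(-c2oc3c(OC)c(OC(C)(C)C)c(OC(C)(C)C)c(O)c3c(=O)c2OC)cc1OC(=O)C(C)(C)C
F10 | step 8 | 5-(5,6,7-trihydroxy-3,8-dimethoxy-4-oxo-4H-chromen-2-yl)-2-methoxy-1,3-phenylene bis(2,2-dimethylpropanoate) | COc1c(OC(=O)C(C)(C)C)cc(-c2oc3c(OC)c(O)c(O)c(O)c3c(=O)c2OC)cc1OC(=O)C(C)(C)C
F11 | step 8 | 5-(7-benzyloxy-5,6-dihydroxy-3,8-dimethoxy-4-oxo-4H-chromen-2-yl)-2-methoxy-1,3-phenylene bis(2,2-dimethylpropanoate) | COc1c(OC(=O)C(C)(C)C)cc(-c2oc3c(OC)c(OCc4ccccc4)c(O)c(O)c3c(=O)c2OC)cc1OC(=O)C(C)(C)C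
F12 | step 8 | 5-(7-benzyloxy-5-hydroxy-3,6,8-trimethoxy-4-oxo-4H-chromen-2-yl)-2-methoxy-1,3-phenylene bis(2,2-dimethylpropanoate) | COc1c(OC(=O)C(C)(C)C)cc(-c2oc3c(OC)c(OCc4ccccc4)c(OC)c(O)c3c(=O)c2OC)cc1OC(=O)C(C)(C)C
F13 | step 7 | 3-hydroxy-4-methoxycyclobut-3-ene-1,2-dione (methyl hydrogen squarate) | COC1=C(O)C(=O)C1=O
F14 | step 7 | silver 2-methoxy-3,4-dioxocyclobut-1-en-1-olate | COC1=C([O-])C(=O)C1=O.[Ag+]
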